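## Retrosynthetic overview

1. The C6-prenyl group comes from a C6-allyl group by cross-metathesis. The allyl group comes from the 7-O-allyl ether of isocaviunin by aromatic Claisen rearrangement. C8 carries OMe, so only C6 is open.
2. Ring C comes from acid ring closure of a 2-aryl-3,3-dimethoxypropiophenone, which comes from the oxidative 1,2-aryl shift of a chalcone.
3. Key C–C bond: the chalcone comes from a Claisen–Schmidt aldol condensation of a ring A acetophenone with 2,4,5-trimethoxybenzaldehyde (ring B).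
4. The ring A acetophenone comes from mirror-symmetric 5-benzyloxy-2-methoxy-1,3-bis(MOM-oxy)benzene, made from 2,4,6-trihydroxybenzaldehyde (CHO → OMe by Baeyer–Villiger). Bn on the future O-5 and MOM on the future O-1 and O-7 fix the direction of ring closure.
5. Rings A and B are bought as arenes. Ring C is the only ring formed (step 9).

Assumption: the target has no stereocentre and no stereogenic double bond, so it is achiral and needs no enantiocontrol. The sp3 centres formed on the way are racemic and are erased later.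

## Route

Step 1
Reactants: 1 2,4,6-trihydroxybenzaldehyde
Product: 2 4-(benzyloxy)-2,6-dihydroxybenzaldehyde
Conditions: BnBr (1.0 equiv), NaHCO3 (1.2 equiv), MeCN, 70 °C
Reagents that add atoms: benzyl bromide, BrCc1ccccc1
Why: In this Williamson etherification the weak base ionises only the 4-OH (para to CHO, most acidic), because both ortho OH groups are hydrogen-bonded to the formyl oxygen.

Step 2
Reactants: 2 4-(benzyloxy)-2,6-dihydroxybenzaldehyde
Product: 3 4-(benzyloxy)-2,6-bis(methoxymethoxy)benzaldehyde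
Conditions: NaH (2.5 equiv), MOMCl (2.8 equiv), DMF, 0 °C → rt
Reagents that add atoms: chloromethyl methyl ether (MOMCl), COCCl
Why: In this Williamson-type O-alkylation NaH deprotonates both chelated, symmetry-equivalent phenols irreversibly, so only one product is possible.

Step 3
Reactants: 3 4-(benzyloxy)-2,6-bis(methoxymethoxy)benzaldehyde
Product: 5 4-(benzyloxy)-2,6-bis(methoxymethoxy)phenol, via aryl formate 4 (not isolated)
Conditions: mCPBA (1.15 equiv), CH2Cl2, 0 °C → rt; then K2CO3 (0.2 equiv), MeOH, rt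
Reagents that add atoms: mCPBA (3-chloroperoxybenzoic acid), OOC(=O)c1cccc(Cl)c1
Why: In this Baeyer–Villiger (Dakin-type) oxidation the very electron-rich aryl group migrates in the Criegee adduct, and the formate is then methanolysed under conditions that leave MOM and Bn untouched.

Step 4
Reactants: 5 4-(benzyloxy)-2,6-bis(methoxymethoxy)phenol
Product: 6 5-(benzyloxy)-2-methoxy-1,3-bis(methoxymethoxy)benzene
Conditions: MeI (1.5 equiv), K2CO3 (2 equiv), acetone, reflux (5 is used at once)
Reagents that add atoms: iodomethane, CI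
Why: Williamson O-methylation of the only free OH installs the future 8-OMe group without any regiochemical choice.

Step 5
Reactants: 6 5-(benzyloxy)-2-methoxy-1,3-bis(methoxymethoxy)benzene
Product: 7 1-(benzyloxy)-2-bromo-4-methoxy-3,5-bis(methoxymethoxy)benzene
Conditions: NBS (1.0 equiv), MeCN, 0 °C, dark
Reagents that add atoms: N-bromosuccinimide, O=C1CCC(=O)N1Br
Why: This is an electrophilic aromatic bromination in which the two free ring positions are equivalent by symmetry, so a single monobromide forms under neutral conditions that spare the MOM groups.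

Step 6
Reactants: 7 1-(benzyloxy)-2-bromo-4-methoxy-3,5-bis(methoxymethoxy)benzene
Product: 10 1-[6-(benzyloxy)-3-methoxy-2,4-bis(methoxymethoxy)phenyl]ethan-1-one, via aryllithium 8 (not isolated), via lithium hemiaminal alkoxide 9 (not isolated)
Conditions: n-BuLi (1.05 equiv), THF, −78 °C, 20 min; MeC(O)N(OMe)Me (1.5 equiv), −78 → 0 °C; H2O quench
Reagents that add atoms: N-methoxy-N-methylacetamide, CC(=O)N(C)OC
Why: Bromine–lithium exchange at −78 °C is faster than benzylic deprotonation, and in the Weinreb ketone synthesis the chelated tetrahedral adduct survives until the quench, so no over-addition occurs.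

Step 7
Reactants: 10 1-[6-(benzyloxy)-3-methoxy-2,4-bis(methoxymethoxy)phenyl]ethan-1-one; 11 2,4,5-trimethoxybenzaldehyde
Product: 13 (E)-1-[6-(benzyloxy)-3-methoxy-2,4-bis(methoxymethoxy)phenyl]-3-(2,4,5-trimethoxyphenyl)prop-2-en-1-one, via aldol adduct 12 (not isolated)
Conditions: KOH (50% aq.), EtOH, rt, 24–48 h
Reagents that add atoms: none
Why: In this Claisen–Schmidt crossed aldol condensation only the ketone can enolise and only the aldehyde is a good acceptor, and E1cB dehydration gives the conjugated E-enone as the thermodynamic isomer.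

Step 8
Reactants: 13 (E)-chalcone
Product: 14 1-[6-(benzyloxy)-3-methoxy-2,4-bis(methoxymethoxy)phenyl]-3,3-dimethoxy-2-(2,4,5-trimethoxyphenyl)propan-1-one (racemic)
Conditions: Tl(NO3)3·3H2O (1.1 equiv), MeOH, rt, 3–6 h; filter off TlNO3
Reagents that add atoms: methanol, CO
Why: In this oxidative 1,2-aryl migration trivalent thallium and MeOH add across the enone, the electron-rich trimethoxyphenyl group shifts to the α-carbon as monovalent thallium leaves, and MeOH traps the oxocarbenium ion; the new centre is racemic and is erased in step 9.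

Step 9
Reactants: 14 rearranged dimethyl acetal
Product: 17 5-(benzyloxy)-7-hydroxy-8-methoxy-3-(2,4,5-trimethoxyphenyl)-4H-chromen-4-one, via diphenol acetal 15 (not isolated), via 2-methoxyisoflavanone 16 (not isolated)
Conditions: conc. HCl (ca. 5% v/v), MeOH, reflux, 2 h
Reagents that add atoms: none
Why: Acid-catalysed acetal exchange removes both MOM groups, only the ortho OH next to OMe can reach the acetal carbon because O-6 of the ketone stays benzylated, and transacetalisation followed by elimination of MeOH gives the 8-methoxy isoflavone alone.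

Step 10
Reactants: 17 5-(benzyloxy)-7-hydroxy-8-methoxy-3-(2,4,5-trimethoxyphenyl)-4H-chromen-4-one
Product: 18 isocaviunin [5,7-dihydroxy-8-methoxy-3-(2,4,5-trimethoxyphenyl)-4H-chromen-4-one]
Conditions: H2 (1 atm), 10% Pd/C, EtOAc–MeOH, rt, stopped at full conversion
Reagents that add atoms: none
Why: Catalytic hydrogenolysis of the aryl benzyl ether is much faster than reduction of the isoflavone C2=C3 bond at 1 atm.

Step 11
Reactants: 18 isocaviunin
Product: 19 5-hydroxy-8-methoxy-7-(prop-2-en-1-yloxy)-3-(2,4,5-trimethoxyphenyl)-4H-chromen-4-one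
Conditions: allyl bromide (1.1 equiv), K2CO3 (1.2 equiv), acetone, reflux
Reagents that add atoms: allyl bromide, C=CCBr
Why: This Williamson etherification is regioselective because the 7-OH is the acidic vinylogous-acid phenol, whereas the 5-OH is tied up in a hydrogen bond to C4=O.

Step 12
Reactants: 19 7-O-allyl ether
Product: 21 5,7-dihydroxy-8-methoxy-6-(prop-2-en-1-yl)-3-(2,4,5-trimethoxyphenyl)-4H-chromen-4-one, via ortho-dienone 20 (not isolated)
Conditions: PhNEt2, 200 °C, Ar, 3 h
Reagents that add atoms: none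
Why: In this aromatic Claisen [3,3] rearrangement, migration to C8 gives a dienone that cannot tautomerise and reverts, so the allyl group ends at C6, where enolisation restores the arene.

Step 13
Reactants: 21 6-allyl isoflavone
Product: 22 6-prenylisocaviunin [5,7-dihydroxy-8-methoxy-6-(3-methylbut-2-en-1-yl)-3-(2,4,5-trimethoxyphenyl)-4H-chromen-4-one]
Conditions: second-generation Grubbs catalyst RuCl2(=CHPh)(PCy3)(SIMes) (5 mol %), 1,4-benzoquinone (10 mol %), 2-methylbut-2-ene/CH2Cl2 1:1, 40 °C, sealed tube, 12 h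
Reagents that add atoms: 2-methylbut-2-ene, CC=C(C)C
Why: Olefin cross-metathesis of the terminal allyl group with a large excess of 2-methylbut-2-ene is driven by loss of propene, tolerates phenols, and has no E/Z issue because the new alkene terminus carries two methyl groups.

## Compound list

1 | 2,4,6-trihydroxybenzaldehyde | O=Cc1c(O)cc(O)cc1O | starting material
2 | 4-(benzyloxy)-2,6-dihydroxybenzaldehyde | O=Cc1c(O)cc(OCc2ccccc2)cc1O | intermediate
3 | 4-(benzyloxy)-2,6-bis(methoxymethoxy)benzaldehyde | O=Cc1c(OCOC)cc(OCc2ccccc2)cc1OCOC | intermediate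
4 | 4-(benzyloxy)-2,6-bis(methoxymethoxy)phenyl formate (aryl formate; not isolated) | O=COc1c(OCOC)cc(OCc2ccccc2)cc1OCOC | intermediate
5 | 4-(benzyloxy)-2,6-bis(methoxymethoxy)phenol | Oc1c(OCOC)cc(OCc2ccccc2)cc1OCOC | intermediate
6 | 5-(benzyloxy)-2-methoxy-1,3-bis(methoxymethoxy)benzene | COc1c(OCOC)cc(OCc2ccccc2)cc1OCOC | intermediate
7 | 1-(benzyloxy)-2-bromo-4-methoxy-3,5-bis(methoxymethoxy)benzene | COc1c(OCOC)cc(OCc2ccccc2)c(Br)c1OCOC | intermediate
8 | [6-(benzyloxy)-3-methoxy-2,4-bis(methoxymethoxy)phenyl]lithium (aryllithium; not isolated) | COc1c(OCOC)cc(OCc2ccccc2)c([Li])c1OCOC | intermediate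
9 | lithium 1-aryl-1-[methoxy(methyl)amino]ethan-1-olate (lithium hemiaminal alkoxide; racemic; not isolated) | COc1c(OCOC)cc(OCc2ccccc2)c(C(C)([O-])N(C)OC)c1OCOC.[Li+] | intermediate
10 | 1-[6-(benzyloxy)-3-methoxy-2,4-bis(methoxymethoxy)phenyl]ethan-1-one | COc1c(OCOC)cc(OCc2ccccc2)c(C(C)=O)c1OCOC | intermediate
11 | 2,4,5-trimethoxybenzaldehyde | COc1cc(OC)c(C=O)cc1OC | starting material
12 | 1-[6-(benzyloxy)-3-methoxy-2,4-bis(methoxymethoxy)phenyl]-3-hydroxy-3-(2,4,5-trimethoxyphenyl)propan-1-one (aldol adduct; racemic; not isolated) | COc1cc(OC)c(C(O)CC(=O)c2c(OCc3ccccc3)cc(OCOC)c(OC)c2OCOC)cc1OC | intermediate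
13 | (E)-1-[6-(benzyloxy)-3-methoxy-2,4-bis(methoxymethoxy)phenyl]-3-(2,4,5-trimethoxyphenyl)prop-2-en-1-one | COc1cc(OC)c(/C=C/C(=O)c2c(OCc3ccccc3)cc(OCOC)c(OC)c2OCOC)cc1OC | intermediate
14 | 1-[6-(benzyloxy)-3-methoxy-2,4-bis(methoxymethoxy)phenyl]-3,3-dimethoxy-2-(2,4,5-trimethoxyphenyl)propan-1-one (racemic) | COC(OC)C(C(=O)c1c(OCc2ccccc2)cc(OCOC)c(OC)c1OCOC)c1cc(OC)c(OC)cc1OC | intermediate
15 | 1-[6-(benzyloxy)-2,4-dihydroxy-3-methoxyphenyl]-3,3-dimethoxy-2-(2,4,5-trimethoxyphenyl)propan-1-one (diphenol acetal; racemic; not isolated) | COC(OC)C(C(=O)c1c(OCc2ccccc2)cc(O)c(OC)c1O)c1cc(OC)c(OC)cc1OC | intermediate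
16 | 5-(benzyloxy)-7-hydroxy-2,8-dimethoxy-3-(2,4,5-trimethoxyphenyl)chroman-4-one (2-methoxyisoflavanone; diastereomer mixture, racemic; not isolated) | COC1Oc2c(OC)c(O)cc(OCc3ccccc3)c2C(=O)C1c1cc(OC)c(OC)cc1OC | intermediate
17 | 5-(benzyloxy)-7-hydroxy-8-methoxy-3-(2,4,5-trimethoxyphenyl)-4H-chromen-4-one | COc1cc(OC)c(-c2coc3c(OC)c(O)cc(OCc4ccccc4)c3c2=O)cc1OC | intermediate
18 | isocaviunin [5,7-dihydroxy-8-methoxy-3-(2,4,5-trimethoxyphenyl)-4H-chromen-4-one] | COc1cc(OC)c(-c2coc3c(OC)c(O)cc(O)c3c2=O)cc1OC | intermediate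
19 | 5-hydroxy-8-methoxy-7-(prop-2-en-1-yloxy)-3-(2,4,5-trimethoxyphenyl)-4H-chromen-4-one | COc1cc(OC)c(-c2coc3c(OC)c(OCC=C)cc(O)c3c2=O)cc1OC | intermediate
20 | 6-allyl-5-hydroxy-8-methoxy-3-(2,4,5-trimethoxyphenyl)-6H-chromene-4,7-dione (ortho-dienone; racemic; not isolated) | COc1cc(OC)c(C2=COC3=C(OC)C(=O)C(CC=C)C(O)=C3C2=O)cc1OC | intermediate
21 | 5,7-dihydroxy-8-methoxy-6-(prop-2-en-1-yl)-3-(2,4,5-trimethoxyphenyl)-4H-chromen-4-one | COc1cc(OC)c(-c2coc3c(OC)c(O)c(CC=C)c(O)c3c2=O)cc1OC | intermediate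
22 | 6-prenylisocaviunin [5,7-dihydroxy-8-methoxy-6-(3-methylbut-2-en-1-yl)-3-(2,4,5-trimethoxyphenyl)-4H-chromen-4-one] | COc1cc(OC)c(-c2coc3c(OC)c(O)c(CC=C(C)C)c(O)c3c2=O)cc1OC | target

## Summary

Total step count: 13.
Longest linear sequence: 13 steps (1 → 22). Compound 11 is bought.

**Three steps most likely to fail**

**Step 8.** The very electron-rich ring B may be over-oxidised, and the released acid may strip MOM groups early. The fallback sets out from 13 and avoids thallium. It uses an acyl shift instead of an aryl shift.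
- Weitz–Scheffer epoxidation (30% H2O2, NaOH, MeOH–THF, 0 °C) gives the racemic trans-chalcone epoxide F2.
- BF3·OEt2 (CH2Cl2, −20 °C) opens the epoxide at the benzylic carbon. A 1,2-aroyl shift then gives 3-[6-(benzyloxy)-3-methoxy-2,4-bis(methoxymethoxy)phenyl]-3-oxo-2-(2,4,5-trimethoxyphenyl)propanal F3.
- HCl in refluxing MeOH removes the MOM groups and cyclodehydrates F3. The route is rejoined at 17.

**Step 13.** Ruthenium hydride species may isomerise the allyl group to a propenyl group, and the flanking phenols may slow turnover. The fallback sets out from 18 and brings in all five prenyl carbons by a rearrangement.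
- The 7-OH is alkylated with 3-chloro-3-methylbut-1-yne (CuCl2 cat., DBU, MeCN, 0 °C). This gives 5-hydroxy-8-methoxy-7-[(2-methylbut-3-yn-2-yl)oxy]-3-(2,4,5-trimethoxyphenyl)-4H-chromen-4-one F4.
- Semi-hydrogenation (H2, Lindlar catalyst Pd/CaCO3 poisoned with Pb(OAc)2, quinoline, EtOAc) gives 5-hydroxy-8-methoxy-7-[(2-methylbut-3-en-2-yl)oxy]-3-(2,4,5-trimethoxyphenyl)-4H-chromen-4-one F5.
- Heating F5 in PhNEt2 at 130 °C triggers an aromatic Claisen rearrangement with allyl inversion, which places a normal prenyl group on the only open ortho carbon, C6. The route is rejoined at 22.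

**Step 1.** The dibenzyl ether or C-benzylated material may form alongside the mono-ether. The fallback sets out from 1 and replaces selective protection with selective deprotection.
- Exhaustive benzylation (BnBr 3.5 equiv, K2CO3, DMF, 60 °C) gives 2,4,6-tris(benzyloxy)benzaldehyde F1.
- MgBr2·OEt2 (3 equiv, toluene–Et2O, reflux) cleaves only the two benzyl ethers that can chelate magnesium together with the formyl oxygen. The para ether stays. The route is rejoined at 2.

## Further compounds

F1 | step 1 | 2,4,6-tris(benzyloxy)benzaldehyde | O=Cc1c(OCc2ccccc2)cc(OCc2ccccc2)cc1OCc1ccccc1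
F2 | step 8 | [6-(benzyloxy)-3-methoxy-2,4-bis(methoxymethoxy)phenyl][trans-3-(2,4,5-trimethoxyphenyl)oxiran-2-yl]methanone (racemic, one enantiomer drawn) | O=C(c1c(OCc2ccccc2)cc(OCOC)c(OC)c1OCOC)[C@@H]1O[C@H]1c1cc(OC)c(OC)cc1OC
F3 | step 8 | 3-[6-(benzyloxy)-3-methoxy-2,4-bis(methoxymethoxy)phenyl]-3-oxo-2-(2,4,5-trimethoxyphenyl)propanal (racemic) | O=CC(C(=O)c1c(OCc2ccccc2)cc(OCOC)c(OC)c1OCOC)c1cc(OC)c(OC)cc1OC
F4 | step 13 | 5-hydroxy-8-methoxy-7-[(2-methylbut-3-yn-2-yl)oxy]-3-(2,4,5-trimethoxyphenyl)-4H-chromen-4-one | COc1cc(OC)c(-c2coc3c(OC)c(OC(C)(C)C#C)cc(O)c3c2=O)cc1OC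
F5 | step 13 | 5-hydroxy-8-methoxy-7-[(2-methylbut-3-en-2-yl)oxy]-3-(2,4,5-trimethoxyphenyl)-4H-chromen-4-one | COc1cc(OC)c(-c2coc3c(OC)c(OC(C)(C)C=C)cc(O)c3c2=O)cc1OC
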